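Assumption: the target SMILES contains no stereocentre and no C=C geometry. The compound is achiral, so the structure as drawn is the only form to be made.

## Retrosynthetic overview

1. The formyl group comes off first: Vilsmeier–Haack formylation of 2-nonadecylpyrrole at its only free α-position is the last step.
2. The pyrrole is the only ring built. It comes from a Paal–Knorr closure of 4-oxotricosanal with ammonia, and the aldehyde is carried as a dioxolane until then.
3. The key C–C bond is C1'–C2' of the side chain. It is made by crossed aldol addition of the methyl-side enolate of 4-(1,3-dioxolan-2-yl)butan-2-one to octadecanal, followed by dehydration and hydrogenation.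
4. Octadecanal comes from octadecan-1-ol. The keto acetal comes from the Grignard reagent of 2-(2-bromoethyl)-1,3-dioxolane and N-methoxy-N-methylacetamide.
5. Ring order: the dioxolane is bought and is lost in the same step that forms the pyrrole.

## Route

Step 1
Reactants: 1 octadecan-1-ol
Product: 2 octadecanal
Conditions: TEMPO (0.1 equiv), PhI(OAc)2 (1.1 equiv), CH2Cl2, rt, 4 h
Reagents that add atoms: none
Why: This oxoammonium (TEMPO) catalysed alcohol oxidation runs water-free at room temperature, so the waxy alcohol stays dissolved and the aldehyde cannot hydrate and over-oxidise to the acid.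

Step 2
Reactants: 3 2-(2-bromoethyl)-1,3-dioxolane; 4 N-methoxy-N-methylacetamide
Product: 7 keto acetal 4-(1,3-dioxolan-2-yl)butan-2-one, via Grignard reagent 5 (not isolated), via magnesium chelate 6 (not isolated)
Conditions: Mg turnings (1.3 equiv), THF, 25–30 °C; then 4 (0.85 equiv), 0 °C → rt; sat. aq NH4Cl
Reagents that add atoms: magnesium, [Mg] (held only in 5 and 6, absent from 7)
Why: Forming the Grignard reagent below 30 °C keeps the acetal-bearing organomagnesium intact, and the Weinreb ketone synthesis rests at chelate 6 until the buffered quench, so no tertiary alcohol forms and the dioxolane survives.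

Step 3
Reactants: 7 4-(1,3-dioxolan-2-yl)butan-2-one; 2 octadecanal
Product: 10 aldol adduct 1-(1,3-dioxolan-2-yl)-5-hydroxydocosan-3-one (racemic), via lithium enolate 8 (not isolated), via lithium aldolate 9 (not isolated)
Conditions: 7 (1.2 equiv), LiN(i-Pr)2 (commercial solution, 1.15 equiv), THF, −78 °C, 45 min; 2 (1.0 equiv, dilute in THF), −78 → −40 °C; AcOH (1.3 equiv) in THF, −40 °C
Reagents that add atoms: lithium diisopropylamide, [Li+].CC(C)[N-]C(C)C (its lithium is held only in 8 and 9)
Why: In this directed crossed aldol addition the hindered amide irreversibly deprotonates the CH3 side of the methyl ketone, the preformed enolate adds to the aldehyde faster than it deprotonates it, and the new carbinol centre C5 forms as a racemate that step 4 erases.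

Step 4
Reactants: 10 1-(1,3-dioxolan-2-yl)-5-hydroxydocosan-3-one
Product: 12 enone (E)-1-(1,3-dioxolan-2-yl)docos-4-en-3-one, via mesylate 11 (not isolated)
Conditions: MsCl (1.5 equiv), Et3N (4 equiv), CH2Cl2, 0 °C → rt, 3 h
Reagents that add atoms: methanesulfonyl chloride, CS(=O)(=O)Cl (held only in 11, absent from 12)
Why: Mesylation followed by E1cB elimination of the β-mesyloxy ketone gives the conjugated (E)-enone under mild base that leaves the acetal untouched, and it removes the only stereocentre of the route.

Step 5
Reactants: 12 (E)-1-(1,3-dioxolan-2-yl)docos-4-en-3-one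
Product: 13 1-(1,3-dioxolan-2-yl)docosan-3-one
Conditions: H2 (1 atm), Pd/C (10 wt % Pd, 5 mol %), EtOAc–THF 1:1, rt
Reagents that add atoms: none
Why: Heterogeneous catalytic hydrogenation saturates the conjugated C=C much faster than the dialkyl ketone, and the neutral aprotic solvent keeps the dioxolane intact.

Step 6
Reactants: 13 1-(1,3-dioxolan-2-yl)docosan-3-one
Product: 15 2-nonadecyl-1H-pyrrole, via 4-oxotricosanal 14 (not isolated)
Conditions: 2 M aq HCl (0.3 equiv), THF, 45 °C, 3 h; then NH4OAc (10 equiv), EtOH, 65 °C, N2, dark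
Reagents that add atoms: ammonium acetate, CC(=O)[O-].[NH4+] (ring nitrogen); water, O (aldehyde oxygen of 14 only)
Why: Acid-catalysed acetal hydrolysis frees the 1,4-keto aldehyde, which in the Paal–Knorr pyrrole synthesis condenses with ammonia and loses two molecules of water, with aromatisation driving the ring closure.

Step 7
Reactants: 15 2-nonadecyl-1H-pyrrole
Product: 17 5-nonadecyl-1H-pyrrole-2-carbaldehyde (target), via iminium chloride 16 (not isolated)
Conditions: POCl3 (1.2 equiv), DMF (1.5 equiv), ClCH2CH2Cl, 0 °C, 20 min; 15, 0 °C → rt, 2 h; aq NaOAc (6 equiv), 80 °C, 30 min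
Reagents that add atoms: N,N-dimethylformamide, CN(C)C=O (formyl carbon); water, O (aldehyde oxygen); phosphoryl chloride, O=P(Cl)(Cl)Cl (chloride counter-ion of 16 only)
Why: In the Vilsmeier–Haack formylation the chloroiminium ion attacks the electron-rich 2-alkylpyrrole at its only free α-position, and the deactivating iminium group of 16 blocks a second attack before hydrolysis releases the aldehyde.

## Compound list

1 | octadecan-1-ol | CCCCCCCCCCCCCCCCCCO | starting material
2 | octadecanal | CCCCCCCCCCCCCCCCCC=O | intermediate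
3 | 2-(2-bromoethyl)-1,3-dioxolane | BrCCC1OCCO1 | starting material
4 | N-methoxy-N-methylacetamide | CC(=O)N(C)OC | starting material
5 | [2-(1,3-dioxolan-2-yl)ethyl]magnesium bromide | Br[Mg]CCC1OCCO1 | intermediate
6 | bromomagnesium 4-(1,3-dioxolan-2-yl)-2-[methoxy(methyl)amino]butan-2-olate | CC(CCC1OCCO1)(O[Mg]Br)N(C)OC | intermediate
7 | 4-(1,3-dioxolan-2-yl)butan-2-one | CC(=O)CCC1OCCO1 | intermediate
8 | lithium 4-(1,3-dioxolan-2-yl)but-1-en-2-olate | C=C(O[Li])CCC1OCCO1 | intermediate
9 | lithium 1-(1,3-dioxolan-2-yl)-3-oxodocosan-5-olate (racemic) | CCCCCCCCCCCCCCCCCC(O[Li])CC(=O)CCC1OCCO1 | intermediate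
10 | 1-(1,3-dioxolan-2-yl)-5-hydroxydocosan-3-one (racemic) | CCCCCCCCCCCCCCCCCC(O)CC(=O)CCC1OCCO1 | intermediate
11 | 1-(1,3-dioxolan-2-yl)-3-oxodocosan-5-yl methanesulfonate (racemic) | CCCCCCCCCCCCCCCCCC(OS(C)(=O)=O)CC(=O)CCC1OCCO1 | intermediate
12 | (E)-1-(1,3-dioxolan-2-yl)docos-4-en-3-one | CCCCCCCCCCCCCCCCC/C=C/C(=O)CCC1OCCO1 | intermediate
13 | 1-(1,3-dioxolan-2-yl)docosan-3-one | CCCCCCCCCCCCCCCCCCCC(=O)CCC1OCCO1 | intermediate
14 | 4-oxotricosanal | CCCCCCCCCCCCCCCCCCCC(=O)CCC=O | intermediate
15 | 2-nonadecyl-1H-pyrrole | CCCCCCCCCCCCCCCCCCCc1ccc[nH]1 | intermediate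
16 | dimethyl[(5-nonadecyl-1H-pyrrol-2-yl)methylidene]ammonium chloride | CCCCCCCCCCCCCCCCCCCc1ccc(C=[N+](C)C)[nH]1.[Cl-] | intermediate
17 | 5-nonadecyl-1H-pyrrole-2-carbaldehyde | CCCCCCCCCCCCCCCCCCCc1ccc(C=O)[nH]1 | target

## Step count and risks

Total step count: 7. Longest linear sequence: 6 (steps 1 or 2, then 3, 4, 5, 6 and 7).

**Step 3 is the most exposed.** Three things could erode the yield: partial enolisation on the CH2 side of 7, proton transfer to the enolisable aldehyde, and poor solubility of 2 in the cold.
- The fallback sets out from 7 and comes back at 10.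
- Ketone 7 is condensed with 1,1-dimethylhydrazine (EtOH, cat. AcOH, reflux) to give 2-[4-(1,3-dioxolan-2-yl)butan-2-ylidene]-1,1-dimethylhydrazine F1.
- n-BuLi in THF at 0 °C metalates F1 at the less substituted carbon only, giving the lithium aza-enolate F2.
- F2 is more nucleophilic and less basic toward 2. It adds at −78 °C and, after an AcOH quench, gives 1-(1,3-dioxolan-2-yl)-3-(2,2-dimethylhydrazinylidene)docosan-5-ol F3.
- Cu(OAc)2 in THF–water at pH 7 hydrolyses the C=N bond without dehydrating the carbinol or opening the dioxolane, and this delivers 10.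

**Step 6 is second.** Keto aldehyde 14 can oligomerise with ammonia or close to the furan, and the N–H pyrrole 15 is sensitive to acid and air.
- The fallback sets out from 13 and comes back at 15.
- 13 is hydrolysed to 14 as before.
- 14 is then condensed with the primary amine 2-(phenylsulfonyl)ethanamine (hydrochloride, NaOAc, EtOH, 60 °C). This closes faster and more cleanly than ammonia and gives the robust, chromatographable 2-nonadecyl-1-[2-(phenylsulfonyl)ethyl]-1H-pyrrole F4.
- NaH in DMF at rt triggers a retro-Michael (E1cB) loss of the N-substituent, giving sodium 2-nonadecylpyrrol-1-ide F5.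
- A water quench protonates F5 to 15.

**Step 2 is third.** Grignard reagent 5 decomposes if it warms, and the small ketone 7 is partly lost to the aqueous phase.
- The fallback sets out from 3 and comes back at 7. It reverses the polarity, so that 3 acts as the electrophile.
- 2-Methyl-1,3-dithiane is lithiated (n-BuLi, THF, −30 °C) to 2-lithio-2-methyl-1,3-dithiane F6.
- Bromide 3 alkylates F6 (−78 °C → rt) to give 2-[2-(2-methyl-1,3-dithian-2-yl)ethyl]-1,3-dioxolane F7.
- MeI and CaCO3 in MeCN–water at 40 °C unmask the ketone under neutral conditions that spare the dioxolane, giving 7.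

## Further compounds

F1 | step 3 | 2-[4-(1,3-dioxolan-2-yl)butan-2-ylidene]-1,1-dimethylhydrazine | CC(CCC1OCCO1)=NN(C)C
F2 | step 3 | lithium aza-enolate of F1, metalated at the former methyl carbon | C=C(CCC1OCCO1)N([Li])N(C)C
F3 | step 3 | 1-(1,3-dioxolan-2-yl)-3-(2,2-dimethylhydrazinylidene)docosan-5-ol (racemic) | CCCCCCCCCCCCCCCCCC(O)CC(CCC1OCCO1)=NN(C)C
F4 | step 6 | 2-nonadecyl-1-[2-(phenylsulfonyl)ethyl]-1H-pyrrole | CCCCCCCCCCCCCCCCCCCc1cccn1CCS(=O)(=O)c1ccccc1
F5 | step 6 | sodium 2-nonadecylpyrrol-1-ide | CCCCCCCCCCCCCCCCCCCc1ccc[n-]1.[Na+]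
F6 | step 2 | 2-lithio-2-methyl-1,3-dithiane | CC1([Li])SCCCS1
F7 | step 2 | 2-[2-(2-methyl-1,3-dithian-2-yl)ethyl]-1,3-dioxolane | CC1(CCC2OCCO2)SCCCS1
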